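**Plan**

- Retrosynthesis: cut the C1'–C(ring) bond between side chain and maleic anhydride (a 15‑acetoxyhexadecyl radical from a C17 acid by loss of CO2, plus citraconic anhydride); cut the C15'–O bond by reversing an oxygen insertion (17‑membered lactone back to 2‑methylcyclohexadecanone); cut C15'–C16' (α‑methylation of cyclohexadecanone).
- Enabling feature: the side chain C1'–C16', oxygenated at C15' next to the terminal methyl C16', is the ring of 2‑methylcyclohexadecanone opened between C1 and C2, plus one carboxyl carbon. C2 becomes C15', the methyl becomes C16', C16…C3 become C1'…C14', and C1 is lost as CO2.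
- Forward: the purchased 16‑membered carbocycle is methylated, expanded to the 17‑membered lactone (the only ring made), opened to the chain and acetylated. Decarboxylative radical addition then joins it to the ready‑made ring of citraconic anhydride, and elimination restores the ring C=C.
- Stereochemistry: the single stereocentre (S at C15') is set as S at C2 of the ketone by RAMP‑hydrazone methylation and carried into the C–O bond by the retentive 1,2‑shift; no later step touches it.

Key step: step 4

Remark on the chemistry: hydrazone 6 is written as the Z isomer expected directly from azaenolate alkylation (either C=N isomer is cleaved to the same ketone); the transient centres of 8 and 15 form without control and are left undefined.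

**Route**

Step 1
Reactants: 1 cyclohexadecanone; 2 (R)-1-amino-2-(methoxymethyl)pyrrolidine (RAMP)
Product: 3 RAMP hydrazone of cyclohexadecanone [(R)-N-cyclohexadecylidene-2-(methoxymethyl)pyrrolidin-1-amine]
Conditions: 2 (1.2 equiv), p-toluenesulfonic acid monohydrate (cat.), cyclohexane, reflux, Dean–Stark trap
Reagents that add atoms: RAMP (compound 2), COC[C@H]1CCCN1N
Why: Acid-catalysed condensation of the ketone with the NH2 group of the hydrazine (hydrazone formation) is driven to completion by azeotropic removal of water, and the symmetrical ketone can give only one hydrazone.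

Step 2
Reactants: 3 RAMP hydrazone of cyclohexadecanone; 4 iodomethane
Product: 6 (Z)-RAMP hydrazone of (S)-2-methylcyclohexadecanone [(2R)-2-(methoxymethyl)-N-[(1Z,2S)-2-methylcyclohexadecylidene]pyrrolidin-1-amine], via lithium azaenolate 5 (not isolated)
Conditions: LiN(i-Pr)2 (LDA, 1.2 equiv), Et2O, 0 °C, 4 h; then MeI (1.5 equiv), −100 °C → rt
Reagents that add atoms: iodomethane (compound 4), CI
Why: Enders RAMP-hydrazone alkylation: LiN(i-Pr)2 removes an α-proton to give azaenolate 5, whose ring C=C is cis (E in the acyclic notation) and whose lithium is chelated by the methoxy group, so iodomethane enters from the one open face and the R-auxiliary sets S at C2 (the mirror image of the R-ketone expected from the S-auxiliary with cyclic ketones).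

Step 3
Reactants: 6 (Z)-RAMP hydrazone of (S)-2-methylcyclohexadecanone
Product: 7 (S)-2-methylcyclohexadecanone
Conditions: O3, CH2Cl2, −78 °C; then N2 purge
Reagents that add atoms: ozone, [O-][O+]=O
Why: Ozonolytic cleavage of the hydrazone C=N bond (oxidative hydrazone cleavage) runs at −78 °C without acid or base, so the ketone is released with its enolisable C2 centre still S and the auxiliary leaves as its N-nitrosamine.

Step 4
Reactants: 7 (S)-2-methylcyclohexadecanone
Product: 9 (S)-17-methyl-1-oxacycloheptadecan-2-one [(S)-16-heptadecanolide], via Criegee peroxyhemiketal 8 (not isolated)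
Conditions: (CF3CO)2O, urea–hydrogen peroxide, Na2HPO4, CH2Cl2, 0 °C → rt
Reagents that add atoms: trifluoroperacetic acid (formed in the flask from trifluoroacetic anhydride and urea–hydrogen peroxide), OOC(=O)C(F)(F)F
Why: The peracid adds to the C1 carbonyl of 7 to give the Criegee peroxyhemiketal 8, and the C1–C2 bond anti to the O–O bond then shifts from carbon to oxygen as trifluoroacetate departs (Baeyer–Villiger oxidation). The closest known reaction type is the Baeyer–Villiger conversion of 2-methylcycloalkanones into (ω−1)-lactones. The 17-membered lactone ring arises by one-atom ring expansion of the 16-membered carbocycle (oxygen inserted into C1–C2), not by an end-to-end cyclisation, so no Baldwin mode applies and no high dilution is needed. The C–O stereocentre (C17 of 9, C15' of the target) is controlled by the S configuration at C2 of 7, because the migrating carbon keeps its bonding electron pair and moves suprafacially with retention, S to S. The step needs migration of C2 in preference to C16, which the higher migratory aptitude of the secondary carbon secures, and an intact C2 configuration before migration, which the Na2HPO4 buffer (no free CF3CO2H to enolise the ketone) and the fast reaction of the strongly electrophilic peracid with the otherwise sluggish macrocyclic ketone secure.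

Step 5
Reactants: 9 (S)-17-methyl-1-oxacycloheptadecan-2-one
Product: 10 (S)-16-hydroxyheptadecanoic acid
Conditions: KOH, MeOH/H2O, reflux; then 1 M HCl, 0 °C
Reagents that add atoms: potassium hydroxide, [K+].[OH-]
Why: Saponification (acyl–oxygen cleavage of the lactone) breaks only the C1–O bond, so the C16 carbinol centre stays S, and the 1,16-hydroxy acid does not reclose to a 17-membered ring on acidification.

Step 6
Reactants: 10 (S)-16-hydroxyheptadecanoic acid
Product: 12 (S)-16-acetoxyheptadecanoic acid, via mixed anhydride 11 (not isolated)
Conditions: Ac2O (3 equiv), pyridine, 4-(dimethylamino)pyridine (cat.), CH2Cl2, 0 °C → rt; then H2O, THF, rt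
Reagents that add atoms: acetic anhydride, CC(=O)OC(C)=O; water, O
Why: Nucleophile-catalysed O-acetylation of the secondary alcohol leaves the C16–O bond intact (retention), while the carboxyl group is transiently tied up as mixed anhydride 11, which the aqueous hold hydrolyses back to the acid much faster than the secondary acetate.

Step 7
Reactants: 12 (S)-16-acetoxyheptadecanoic acid
Product: 13 Barton ester [2-thioxopyridin-1(2H)-yl (S)-16-acetoxyheptadecanoate]
Conditions: 1-hydroxypyridine-2(1H)-thione (1.1 equiv), N,N'-dicyclohexylcarbodiimide (1.1 equiv), CH2Cl2, 0 °C → rt, in the dark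
Reagents that add atoms: 1-hydroxypyridine-2(1H)-thione, ON1C=CC=CC1=S
Why: Carbodiimide-mediated esterification of the acid with the N-hydroxy group of the thiohydroxamic acid gives the O-acyl thiohydroxamate (Barton ester formation), which is kept from light until use and does not involve the remote acetate.

Step 8
Reactants: 13 Barton ester; 14 citraconic anhydride (3-methylfuran-2,5-dione)
Product: 16 (S)-16-(4-methyl-2,5-dioxo-2,5-dihydrofuran-3-yl)hexadecan-2-yl acetate (target), via pyridylthio succinic anhydride adduct 15 (not isolated)
Conditions: 14 (5 equiv), hν (250 W tungsten lamp), CH2Cl2, 10–15 °C; then Et3N (0.2 equiv), rt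
Reagents that add atoms: citraconic anhydride (compound 14), CC1=CC(=O)OC1=O
Why: Barton decarboxylation in a radical chain: light cleaves the N–O bond of 13, the acyloxy radical loses CO2, the primary C1' radical adds to the unsubstituted CH carbon of 14 to give the tertiary carbonyl-stabilised radical, which takes the pyridylthio group from a further molecule of 13 to give 15, and the acidic ring proton then allows base-catalysed β-elimination (E1cB) of pyridine-2-thiol to the tetrasubstituted maleic anhydride with the remote S-acetate untouched.

**Compound list**

1 | cyclohexadecanone | O=C1CCCCCCCCCCCCCCC1 | starting material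
2 | (R)-1-amino-2-(methoxymethyl)pyrrolidine (RAMP) | COC[C@H]1CCCN1N | starting material
3 | (R)-N-cyclohexadecylidene-2-(methoxymethyl)pyrrolidin-1-amine | COC[C@H]1CCCN1N=C1CCCCCCCCCCCCCCC1 | intermediate
4 | iodomethane | CI | starting material
5 | lithium azaenolate of 3 (ring C=C cis, not isolated) | COC[C@H]1CCCN1N([Li])/C1=C/CCCCCCCCCCCCCC1 | intermediate
6 | (2R)-2-(methoxymethyl)-N-[(1Z,2S)-2-methylcyclohexadecylidene]pyrrolidin-1-amine | COC[C@H]1CCCN1/N=C1/CCCCCCCCCCCCCC[C@@H]1C | intermediate
7 | (S)-2-methylcyclohexadecanone | O=C1[C@@H](C)CCCCCCCCCCCCCC1 | intermediate
8 | (2S)-1-hydroxy-2-methylcyclohexadecyl trifluoroperacetate (Criegee peroxyhemiketal, either epimer at C1, not isolated) | OC1(OOC(=O)C(F)(F)F)[C@@H](C)CCCCCCCCCCCCCC1 | intermediate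
9 | (S)-17-methyl-1-oxacycloheptadecan-2-one [(S)-16-heptadecanolide] | C[C@H]1CCCCCCCCCCCCCCC(=O)O1 | intermediate
10 | (S)-16-hydroxyheptadecanoic acid | C[C@H](O)CCCCCCCCCCCCCCC(=O)O | intermediate
11 | acetic (S)-16-acetoxyheptadecanoic anhydride (not isolated) | CC(=O)O[C@@H](C)CCCCCCCCCCCCCCC(=O)OC(C)=O | intermediate
12 | (S)-16-acetoxyheptadecanoic acid | CC(=O)O[C@@H](C)CCCCCCCCCCCCCCC(=O)O | intermediate
13 | 2-thioxopyridin-1(2H)-yl (S)-16-acetoxyheptadecanoate (Barton ester) | CC(=O)O[C@@H](C)CCCCCCCCCCCCCCC(=O)ON1C=CC=CC1=S | intermediate
14 | citraconic anhydride (3-methylfuran-2,5-dione) | CC1=CC(=O)OC1=O | starting material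
15 | (2S)-16-[4-methyl-2,5-dioxo-4-(pyridin-2-ylsulfanyl)oxolan-3-yl]hexadecan-2-yl acetate (diastereomer mixture at the two ring carbons, not isolated) | CC(=O)O[C@@H](C)CCCCCCCCCCCCCCC1C(=O)OC(=O)C1(C)Sc1ccccn1 | intermediate
16 | (S)-16-(4-methyl-2,5-dioxo-2,5-dihydrofuran-3-yl)hexadecan-2-yl acetate | CC(=O)O[C@@H](C)CCCCCCCCCCCCCCC1=C(C)C(=O)OC1=O | target

**Count**

Total steps: 8. Longest linear sequence: 8 steps (from cyclohexadecanone 1; compounds 2, 4 and 14 are purchased).

**Three steps most likely to fail**

1. Step 2 (asymmetric methylation). The azaenolate of the conformationally mobile 16-membered ring may form incompletely or as a mixture of C=C geometries, so that iodomethane is delivered with poor facial selectivity. The fallback sets out from 1 and comes back at 9, replacing auxiliary control by an enzymatic resolution after the ring expansion. Cyclohexadecanone 1 would be methylated through its lithium enolate (LiN(i-Pr)2, THF, −78 °C; MeI) to racemic 2-methylcyclohexadecanone F1. Under the conditions of step 4 this should give racemic 17-methyl-1-oxacycloheptadecan-2-one F2. Alcoholysis of F2 with immobilised Candida antarctica lipase B (n-butanol, toluene, 45–60 °C) is expected to open the R-lactone selectively, since large-ring (ω−1)-methyl lactones behave like esters of acyclic secondary alcohols, giving butyl (R)-16-hydroxyheptadecanoate F3. The unreacted S-lactone 9 would be recovered by chromatography, its enantiomeric purity checked, and the route resumed at step 5; at most half of the material is usable.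

2. Step 4 (key ring expansion). Oxygen insertion at the unstrained macrocyclic carbonyl may be slow, leaving time for acid-mediated enolisation (erosion of the C2 configuration) or partial migration of the methylene carbon. The fallback sets out from 1 and comes back at 10; it replaces oxygen insertion by C=C cleavage and moves the origin of the stereocentre to an enzyme. MeMgBr (THF, 0 °C) would add to 1 to give 1-methylcyclohexadecan-1-ol F4. Dehydration (p-toluenesulfonic acid, toluene, reflux) should give 1-methylcyclohexadec-1-ene F5. Oxidative cleavage of the ring C=C (RuCl3 cat., NaIO4, MeCN/EtOAc/H2O) would give 16-oxoheptadecanoic acid F6. A Prelog-selective alcohol dehydrogenase (for example the enzyme of Rhodococcus ruber, 2-propanol as hydride source, buffer) should reduce the methyl ketone to the S-alcohol, (S)-16-hydroxyheptadecanoic acid 10.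

3. Step 8 (radical addition and elimination). Loss of the pyridylthio group may stall at the adduct or run toward the methyl group to give an exocyclic alkene. Premature capture of the alkyl radical by the thiocarbonyl group is countered within the step by the excess of 14. The fallback sets out from 15 and comes back at 16. The photolysis would be worked up without base and adduct 15 isolated as its diastereomer mixture. Oxidation at sulfur (mCPBA, 1 equiv, CH2Cl2, −78 → 0 °C) should give (2S)-16-[4-methyl-2,5-dioxo-4-(pyridin-2-ylsulfinyl)oxolan-3-yl]hexadecan-2-yl acetate F7. Warming in toluene (60–80 °C) should then bring about thermal syn-elimination toward the activated ring hydrogen, which lies cis to sulfur in the expected trans adduct, giving 16. This replaces base-induced β-elimination by a pericyclic sulfoxide elimination that does not depend on deprotonation or on thiolate leaving-group ability.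

**Further compounds**

F1 | step 2 | racemic 2-methylcyclohexadecanone | O=C1C(C)CCCCCCCCCCCCCC1
F2 | step 2 | racemic 17-methyl-1-oxacycloheptadecan-2-one | CC1CCCCCCCCCCCCCCC(=O)O1
F3 | step 2 | butyl (R)-16-hydroxyheptadecanoate | C[C@@H](O)CCCCCCCCCCCCCCC(=O)OCCCC
F4 | step 4 | 1-methylcyclohexadecan-1-ol | CC1(O)CCCCCCCCCCCCCCC1
F5 | step 4 | 1-methylcyclohexadec-1-ene (E/Z mixture) | CC1=CCCCCCCCCCCCCCC1
F6 | step 4 | 16-oxoheptadecanoic acid | CC(=O)CCCCCCCCCCCCCCC(=O)O
F7 | step 8 | (2S)-16-[4-methyl-2,5-dioxo-4-(pyridin-2-ylsulfinyl)oxolan-3-yl]hexadecan-2-yl acetate | CC(=O)O[C@@H](C)CCCCCCCCCCCCCCC1C(=O)OC(=O)C1(C)S(=O)c1ccccn1
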